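## Analysis of the target

Compound 13 (2'-hydroxypiscerythrinetin) is an isoflavone: a 4H-chromen-4-one (rings A and C) that carries ring B on C3. It has no stereocentre; the only stereochemical element in the route is the (E) double bond of a chalcone intermediate, which is consumed again. Ring A has the 5,7-dihydroxy pattern, with the 5-OH chelated to the C4 carbonyl. Ring B is pentasubstituted: C1' is bonded to C3, C2' bears OH, C3' the prenyl group, C4' and C5' methoxy groups, and only C6' keeps a hydrogen. The sensitive parts are the prenyl olefin (lost to hydrogenation, to oxidants and, with the neighbouring 2'-OH, to acid-induced chroman formation), the para-related 2'-OH/5'-OMe pair (an easily oxidised hydroquinone monoether) and C2 of the pyranone (opened by strong nucleophilic base). The difficulty is one of ordering: three phenols must be told apart, the prenyl group must go to C3' only, and it must arrive after every oxidising or reducing step. The strategy rests on the C3–C1' bond: the aryl group sits on C3 next to the carbonyl and not on C2, which is what a 1,2-aryl shift in a chalcone delivers. Ring B, with oxygen on C2' and C4' ortho and para to C1', is an aryl group that migrates very readily.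

## Retrosynthetic reasoning

13 from 12: the two O–benzyl bonds on ring A are cut last. Ring A has to stay masked until the end, because free 5- and 7-hydroxyls would compete with the 2'-hydroxyl in every alkylation. Benzyl ethers survive base, oxidant and protic acid, so they are orthogonal to the acetal protecting group used on ring B. The forward step must cleave them without hydrogen and at low temperature, so that the prenyl olefin is neither reduced nor cyclised.

12 from 11: the C3'–CH2 bond of the prenyl group is cut. An ortho-prenyl phenol is the retron of an aromatic Claisen rearrangement of a 1,1-dimethylallyl aryl ether. In 11 the two ortho positions of O2' are C1' (quaternary) and C3' (free), and the para position C5' is blocked, so only C3' can end up substituted. This makes the regiochemistry of prenylation a consequence of the ring B substitution and not of reagent control.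

11 from 10 from 9: the O2'–C(tertiary) bond is cut. A tertiary allyl ether cannot be made by direct displacement, so the ether is formed at the propargylic stage, where a copper-stabilised cation accepts the phenoxide. The alkyne of 10 is then half-reduced. Compound 9 has exactly one free hydroxyl, so no selectivity question arises.

9 from 6 (key disconnection): the C3–C1' bond and the O1–C2 bond are cut. Reversing the 1,2-aryl shift moves ring B back to the future C2 and opens ring C, which gives the 2'-hydroxychalcone 6. The aryl–C3 bond then needs no cross-coupling partner, and ring C and the C3 substitution arise together. The forward reaction must oxidise the enone with aryl migration and then close ring C. The same acid frees the ring B phenol and leaves the ring A benzyl ethers, so the one hydroxyl needed for the next stage is exposed.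

6 from 3 and 5: the Cα=Cβ bond is cut by a retro-aldol condensation into a methyl ketone and a benzaldehyde. Each half carries all its oxygen atoms already, so no aromatic oxidation is needed later.

3 from 1 and 2, and 5 from 4: only O-protection steps. In 1 the hydroxyl that stays hydrogen-bonded to the acetyl group is the least reactive, so two-fold benzylation leaves exactly the phenol that later becomes O1. In 4 the single phenol is capped as an acid-labile acetal so that it is inert towards the oxidant and is released in the acidic second stage of the key step.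

## Alternatives that were turned down

Alternative 1: ring C is cut at C3–C4 and O1–C2. The salicylaldehyde 2-hydroxy-4,6-bis(methoxymethoxy)benzaldehyde A2 and the alkyne {[4,5-dimethoxy-2-(methoxymethoxy)-3-(3-methylbut-2-en-1-yl)phenyl]ethynyl}trimethylsilane A3 would be annulated by acyl C–H activation with [RhCl(cod)]2 (monovalent rhodium) and Cu(OAc)2 as oxidant. The product would be the 2-silylchromone 3-[4,5-dimethoxy-2-(methoxymethoxy)-3-(3-methylbut-2-en-1-yl)phenyl]-5,7-bis(methoxymethoxy)-2-(trimethylsilyl)-4H-chromen-4-one A1, and acid would then remove the silyl and acetal groups to give 13.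
- For it: it is convergent, the prenyl chemistry is done on a small arene, and no thallium is used. On these points it is stronger than the chosen route.
- Against it: the aryl group reaches C3 only if the silyl group controls the insertion. The formyl group of A2 is flanked by an alkoxy group, which favours decarbonylation of the acyl–rhodium intermediate. The prenyl olefin is exposed to hot copper oxidant. A3 needs about six steps of its own, so the total is not shorter than eight. The final global acid treatment meets the prenyl group next to a free phenol.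
- The chosen route offers in exchange a C3 regiochemistry that cannot go wrong and commodity starting materials.

Alternative 2: ring B is built last by a Dötz benzannulation. The alkyne 3-ethynyl-5,7-bis(methoxymethoxy)-4H-chromen-4-one A5, the carbene complex pentacarbonyl(1,2-dimethoxy-6-methylhepta-2,5-dien-1-ylidene)chromium A6 (zerovalent chromium) and one CO ligand would combine. The product would be 3-[2-hydroxy-4,5-dimethoxy-3-(3-methylbut-2-en-1-yl)phenyl]-5,7-bis(methoxymethoxy)-4H-chromen-4-one A4, with the 2'-OH free.
- For it: the fully substituted ring B, prenyl group included, arises in one step with inherent regiochemistry (the larger alkyne substituent ends next to the new phenol). This is more direct than the three-step ether/Claisen sequence of the chosen route.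
- Against it: A6 is an α-alkoxy alkenyl carbene with a skipped diene, hard to prepare and to handle. A5 is an electron-poor alkyne on a Michael-acceptor chromone, the class for which benzannulation competes poorly with cyclopentannulation and furan formation. The product is released from chromium oxidatively, which endangers its para-methoxyphenol ring. Stoichiometric chromium is no gain over stoichiometric thallium, and both partners need several steps.
- The chosen route relies on a reaction class that is long established for polyalkoxylated chalcones.

Alternative 3: ring A is built by cycloaddition. The diene 1-methoxy-1,3-bis(trimethylsilyloxy)buta-1,3-diene A8 (C1=C2 geometry not defined) would add to the brominated double bond of 3-bromo-5-[4,5-dimethoxy-2-(methoxymethoxy)-3-(3-methylbut-2-en-1-yl)phenyl]-4H-pyran-4-one A9, forming C8–C8a and C4a–C5. Loss of HBr and methanol would aromatise to 5,7-dihydroxy-3-[4,5-dimethoxy-2-(methoxymethoxy)-3-(3-methylbut-2-en-1-yl)phenyl]-4H-chromen-4-one A7.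
- For it: ring A arrives with both hydroxyls free, so no debenzylation in the presence of the prenyl group is needed and no heavy metal oxidant is used. On these points it is stronger than the chosen route.
- Against it: a 4-pyranone is a reluctant dienophile, and A9 has a second enone double bond. A9 must itself be made by attaching a prenylated ring B to a pyranone, so the aryl–C3 bond still costs a separate coupling. The effort goes into the ring that is cheapest to buy.
- The chosen route takes ring A whole from 1 and spends its key step on the bond that defines an isoflavone.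

Key step: step 4

## Route

Assumption: compound 4, chloromethyl methyl ether and 2-methylbut-3-yn-2-ol are purchased. The acetal 7 is racemic at its one stereocentre, which is erased when ring C forms.

Step 1
Reactants: 1 2,4,6-trihydroxyacetophenone; 2 benzyl bromide
Product: 3 1-[2,4-bis(benzyloxy)-6-hydroxyphenyl]ethan-1-one
Conditions: 2 (2.05 equiv), K2CO3 (2.2 equiv), DMF, rt
Reagents that add atoms: none
Why: Williamson etherification; the 4-OH and one ortho-OH are alkylated, while the remaining ortho-OH stays hydrogen-bonded to the acetyl carbonyl and is the least nucleophilic, so the reaction should stop at the dibenzyl ether.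

Step 2
Reactants: 4 2-hydroxy-4,5-dimethoxybenzaldehyde
Product: 5 4,5-dimethoxy-2-(methoxymethoxy)benzaldehyde
Conditions: MOMCl, K2CO3, DMF, 0 °C to rt
Reagents that add atoms: chloromethyl methyl ether, COCCl
Why: O-alkylation of the only phenol as its methoxymethyl ether; the acetal is stable to the base of step 3 and to the oxidant of step 4 and is cleaved by the acid used there.

Step 3
Reactants: 3 1-[2,4-bis(benzyloxy)-6-hydroxyphenyl]ethan-1-one; 5 4,5-dimethoxy-2-(methoxymethoxy)benzaldehyde
Product: 6 (E)-1-[2,4-bis(benzyloxy)-6-hydroxyphenyl]-3-[4,5-dimethoxy-2-(methoxymethoxy)phenyl]prop-2-en-1-one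
Conditions: KOH (50% aq), EtOH/THF, rt; AcOH to pH 6 at 0 °C
Reagents that add atoms: none
Why: Claisen–Schmidt condensation; 5 cannot enolise, and E1cB dehydration of the aldol gives the conjugated (E) enone under thermodynamic control. Benzyl and methoxymethyl ethers are inert to hydroxide, and the mild acidification spares the acetal.

Step 4
Reactants: 6 (E)-1-[2,4-bis(benzyloxy)-6-hydroxyphenyl]-3-[4,5-dimethoxy-2-(methoxymethoxy)phenyl]prop-2-en-1-one
Product: 9 5,7-bis(benzyloxy)-3-(2-hydroxy-4,5-dimethoxyphenyl)-4H-chromen-4-one, via dimethyl acetal 7 (not isolated), via MOM-protected isoflavone 8 (not isolated)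
Conditions: Tl(NO3)3·3H2O (1.1 equiv), MeOH/HC(OMe)3, rt; filter off TlNO3; then 3 M aq HCl, MeOH/THF, 55 °C
Reagents that add atoms: none
Why: This is the Tl(NO3)3 oxidative rearrangement of a 2'-hydroxychalcone to an isoflavone, a known reaction type for polyalkoxylated chalcones. Trivalent thallium adds to the enone C=C with the metal on the α-carbon and methanol on the benzylic β-carbon; as monovalent thallium leaves, C1' of ring B bridges to the α-carbon in a phenonium ion and stays bonded there, which is the C3–C1' bond. The β-carbon is left as a methoxy-stabilised oxocarbenium ion and is trapped by methanol as the racemic dimethyl acetal 7. On acidification one methoxy group ionises, the chelated ring A phenol closes ring C by 6-exo-trig O-attack on that carbon (O1–C2), and loss of the second methanol across C2–C3 gives the chromone 8. Continued heating in methanolic HCl transfers the methoxymethyl group to methanol and frees the 2'-phenol of 9, while the benzyl ethers are stable. No stereocentre remains in 9. The step needs aryl migration to outrun aurone formation, hydride shift and plain 1,2-dimethoxylation, and the 2-alkoxy and 4-methoxy groups ortho and para to C1' secure this by stabilising the bridged cation. The chalcone C=C is the only alkene present, because the prenyl group comes later, so the slight excess of oxidant has one site of attack.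

Step 5
Reactants: 9 5,7-bis(benzyloxy)-3-(2-hydroxy-4,5-dimethoxyphenyl)-4H-chromen-4-one
Product: 10 5,7-bis(benzyloxy)-3-{4,5-dimethoxy-2-[(2-methylbut-3-yn-2-yl)oxy]phenyl}-4H-chromen-4-one
Conditions: 2-methylbut-3-yn-2-ol, (CF3CO)2O, DBU, MeCN, 0 °C (separate flask); then added to 9, DBU, CuCl2·2H2O (cat.), MeCN, 0 °C to rt
Reagents that add atoms: 2-methylbut-3-yn-2-yl trifluoroacetate, CC(C)(C#C)OC(=O)C(F)(F)F (made in the flask from 2-methylbut-3-yn-2-ol, CC(C)(O)C#C, and trifluoroacetic anhydride)
Why: Copper-catalysed propargylic etherification; a copper acetylide ionises to an allenylidene-type cation that the phenoxide captures at the tertiary carbon, which makes a tertiary aryl ether that direct displacement cannot give. 9 has a single free hydroxyl, and DBU at 0 °C should not open the chromone.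

Step 6
Reactants: 10 5,7-bis(benzyloxy)-3-{4,5-dimethoxy-2-[(2-methylbut-3-yn-2-yl)oxy]phenyl}-4H-chromen-4-one
Product: 11 5,7-bis(benzyloxy)-3-{4,5-dimethoxy-2-[(2-methylbut-3-en-2-yl)oxy]phenyl}-4H-chromen-4-one
Conditions: H2 (1 atm), Pd/CaCO3 poisoned with Pb(OAc)2, quinoline, EtOAc, rt
Reagents that add atoms: none
Why: Lindlar semi-hydrogenation of the terminal alkyne to the vinyl group; on the poisoned catalyst the benzyl ethers and the chromone C2=C3 bond should be untouched, and the reaction is stopped after one equivalent of hydrogen.

Step 7
Reactants: 11 5,7-bis(benzyloxy)-3-{4,5-dimethoxy-2-[(2-methylbut-3-en-2-yl)oxy]phenyl}-4H-chromen-4-one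
Product: 12 5,7-bis(benzyloxy)-3-[2-hydroxy-4,5-dimethoxy-3-(3-methylbut-2-en-1-yl)phenyl]-4H-chromen-4-one
Conditions: PhNEt2, 150 °C, Ar
Reagents that add atoms: none
Why: Aromatic Claisen rearrangement; the [3,3] shift inverts the allyl unit, so the 1,1-dimethylallyl ether delivers the linear prenyl group to C3', and tautomerisation restores the phenol. A shift to the quaternary C1' is reversible and the para position C5' is blocked, so C3' is the only outlet; the basic solvent suppresses cyclisation of the product.

Step 8
Reactants: 12 5,7-bis(benzyloxy)-3-[2-hydroxy-4,5-dimethoxy-3-(3-methylbut-2-en-1-yl)phenyl]-4H-chromen-4-one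
Product: 13 2'-hydroxypiscerythrinetin, 5,7-dihydroxy-3-[2-hydroxy-4,5-dimethoxy-3-(3-methylbut-2-en-1-yl)phenyl]-4H-chromen-4-one
Conditions: BCl3 (1 M in CH2Cl2, 5 equiv), C6HMe5 (6 equiv), CH2Cl2, −78 °C; MeOH/CHCl3 quench at −78 °C
Reagents that add atoms: none
Why: Lewis-acid cleavage of aryl benzyl ethers with a non-basic cation scavenger; pentamethylbenzene captures the benzyl cation by Friedel–Crafts alkylation before it can attack the electron-rich rings or the olefin. At −78 °C the methyl ethers and the prenyl group should survive, and no hydrogen is used.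

## Compound list

1 | 2,4,6-trihydroxyacetophenone | CC(=O)c1c(O)cc(O)cc1O | starting material
2 | benzyl bromide | BrCc1ccccc1 | starting material
3 | 1-[2,4-bis(benzyloxy)-6-hydroxyphenyl]ethan-1-one | CC(=O)c1c(O)cc(OCc2ccccc2)cc1OCc1ccccc1 | intermediate
4 | 2-hydroxy-4,5-dimethoxybenzaldehyde | COc1cc(O)c(C=O)cc1OC | starting material
5 | 4,5-dimethoxy-2-(methoxymethoxy)benzaldehyde | COCOc1cc(OC)c(OC)cc1C=O | intermediate
6 | (E)-1-[2,4-bis(benzyloxy)-6-hydroxyphenyl]-3-[4,5-dimethoxy-2-(methoxymethoxy)phenyl]prop-2-en-1-one | O=C(/C=C/c1cc(OC)c(OC)cc1OCOC)c1c(O)cc(OCc2ccccc2)cc1OCc1ccccc1 | intermediate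
7 | 1-[2,4-bis(benzyloxy)-6-hydroxyphenyl]-2-[4,5-dimethoxy-2-(methoxymethoxy)phenyl]-3,3-dimethoxypropan-1-one (racemic) | COC(OC)C(c1cc(OC)c(OC)cc1OCOC)C(=O)c1c(O)cc(OCc2ccccc2)cc1OCc1ccccc1 | intermediate
8 | 5,7-bis(benzyloxy)-3-[4,5-dimethoxy-2-(methoxymethoxy)phenyl]-4H-chromen-4-one | COCOc1cc(OC)c(OC)cc1-c1coc2cc(OCc3ccccc3)cc(OCc3ccccc3)c2c1=O | intermediate
9 | 5,7-bis(benzyloxy)-3-(2-hydroxy-4,5-dimethoxyphenyl)-4H-chromen-4-one | COc1cc(O)c(-c2coc3cc(OCc4ccccc4)cc(OCc4ccccc4)c3c2=O)cc1OC | intermediate
10 | 5,7-bis(benzyloxy)-3-{4,5-dimethoxy-2-[(2-methylbut-3-yn-2-yl)oxy]phenyl}-4H-chromen-4-one | COc1cc(OC(C)(C)C#C)c(-c2coc3cc(OCc4ccccc4)cc(OCc4ccccc4)c3c2=O)cc1OC | intermediate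
11 | 5,7-bis(benzyloxy)-3-{4,5-dimethoxy-2-[(2-methylbut-3-en-2-yl)oxy]phenyl}-4H-chromen-4-one | COc1cc(OC(C)(C)C=C)c(-c2coc3cc(OCc4ccccc4)cc(OCc4ccccc4)c3c2=O)cc1OC | intermediate
12 | 5,7-bis(benzyloxy)-3-[2-hydroxy-4,5-dimethoxy-3-(3-methylbut-2-en-1-yl)phenyl]-4H-chromen-4-one | COc1cc(-c2coc3cc(OCc4ccccc4)cc(OCc4ccccc4)c3c2=O)c(O)c(CC=C(C)C)c1OC | intermediate
13 | 2'-hydroxypiscerythrinetin, 5,7-dihydroxy-3-[2-hydroxy-4,5-dimethoxy-3-(3-methylbut-2-en-1-yl)phenyl]-4H-chromen-4-one | COc1cc(-c2coc3cc(O)cc(O)c3c2=O)c(O)c(CC=C(C)C)c1OC | target

## Step count and least certain steps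

Total: 8 steps. Longest linear sequence: 7 steps (from 1 through 3, 6, 9, 10, 11 and 12 to 13; the branch from 4 is equally long).

Step 4 (key step). Three processes threaten it:
- The nitric acid released by the oxidant may remove the methoxymethyl group too early, and the freed para-methoxyphenol ring would then be oxidised by remaining trivalent thallium.
- If the acetal group on ring B is lost before ring C has closed, the ring B phenol can attack the acetal carbon in a five-membered closure and lead to a benzofuran.
- Ring A oxygen may add to the α-carbon, which gives an aurone.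

The fallback forms the C3–C1' bond by cross-coupling and sets out from 3.
- Heating 3 with N,N-dimethylformamide dimethyl acetal should give (E)-1-[2,4-bis(benzyloxy)-6-hydroxyphenyl]-3-(dimethylamino)prop-2-en-1-one F1.
- Iodine in chloroform with pyridine should cyclise it to 5,7-bis(benzyloxy)-3-iodo-4H-chromen-4-one F2.
- Purchased 2-bromo-4,5-dimethoxyphenol F3 is converted with MOMCl and K2CO3 into 1-bromo-4,5-dimethoxy-2-(methoxymethoxy)benzene F4.
- Bromine–lithium exchange with n-BuLi at −78 °C and quenching with 2-isopropoxy-4,4,5,5-tetramethyl-1,3,2-dioxaborolane should give 2-[4,5-dimethoxy-2-(methoxymethoxy)phenyl]-4,4,5,5-tetramethyl-1,3,2-dioxaborolane F5.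
- Suzuki–Miyaura coupling of F2 and F5 with Pd(dppf)Cl2 and K2CO3 in dioxane/water would give 8, and methanolic HCl as in the second stage of step 4 brings the route back to 9.

No oxidant touches ring B in this sequence and no acetal is present for the ring B phenol to attack.

Step 5. The phenol is flanked by the chromone and may react slowly, while base-induced elimination of the tertiary ester to an enyne uses up the reagent. The fallback sets out from 9 and comes back at 11, bypassing 10 and step 6. The reagent tert-butyl 2-methylbut-3-en-2-yl carbonate F6 is made from 2-methylbut-3-en-2-ol, n-BuLi and Boc2O. With Pd(PPh3)4 (zerovalent palladium) in THF at 0 °C it should transfer the 1,1-dimethylallyl group to the phenol oxygen by Tsuji–Trost allylation at the more substituted terminus.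

Step 7. The tertiary allyl ether may fragment with loss of the five-carbon unit and return of phenol 9 instead of rearranging, and the ortho-prenylphenol formed may cyclise onto its olefin on prolonged heating. The fallback sets out from 9 and comes back at 12. O-alkylation with prenyl bromide and K2CO3 in acetone should give 5,7-bis(benzyloxy)-3-{4,5-dimethoxy-2-[(3-methylbut-2-en-1-yl)oxy]phenyl}-4H-chromen-4-one F7. Montmorillonite K10 in CH2Cl2 at 0 °C should then promote the 1,3-shift of the prenyl group from oxygen to the only free ortho carbon, C3'.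

Step 8. HCl formed during cleavage or quench may protonate the prenyl olefin, and the free 2'-hydroxyl would then close a 2,2-dimethylchroman. Incomplete capture of the benzyl cation would lead to benzylation of the electron-rich rings. The fallback removes the internal nucleophile; it sets out from 12 and comes back at 13.
- Ac2O and pyridine should give 6-[5,7-bis(benzyloxy)-4-oxo-4H-chromen-3-yl]-3,4-dimethoxy-2-(3-methylbut-2-en-1-yl)phenyl acetate F8.
- BCl3 and pentamethylbenzene at −78 °C then give 6-(5,7-dihydroxy-4-oxo-4H-chromen-3-yl)-3,4-dimethoxy-2-(3-methylbut-2-en-1-yl)phenyl acetate F9.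
- K2CO3 in methanol at 0 °C removes the acetate to give 13.

## Further compounds

F1 | step 4 | (E)-1-[2,4-bis(benzyloxy)-6-hydroxyphenyl]-3-(dimethylamino)prop-2-en-1-one | CN(C)/C=C/C(=O)c1c(O)cc(OCc2ccccc2)cc1OCc1ccccc1
F2 | step 4 | 5,7-bis(benzyloxy)-3-iodo-4H-chromen-4-one | O=c1c(I)coc2cc(OCc3ccccc3)cc(OCc3ccccc3)c12
F3 | step 4 | 2-bromo-4,5-dimethoxyphenol (purchased) | COc1cc(O)c(Br)cc1OC
F4 | step 4 | 1-bromo-4,5-dimethoxy-2-(methoxymethoxy)benzene | COCOc1cc(OC)c(OC)cc1Br
F5 | step 4 | 2-[4,5-dimethoxy-2-(methoxymethoxy)phenyl]-4,4,5,5-tetramethyl-1,3,2-dioxaborolane | COCOc1cc(OC)c(OC)cc1B1OC(C)(C)C(C)(C)O1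
F6 | step 5 | tert-butyl 2-methylbut-3-en-2-yl carbonate | C=CC(C)(C)OC(=O)OC(C)(C)C
F7 | step 7 | 5,7-bis(benzyloxy)-3-{4,5-dimethoxy-2-[(3-methylbut-2-en-1-yl)oxy]phenyl}-4H-chromen-4-one | COc1cc(OCC=C(C)C)c(-c2coc3cc(OCc4ccccc4)cc(OCc4ccccc4)c3c2=O)cc1OC
F8 | step 8 | 6-[5,7-bis(benzyloxy)-4-oxo-4H-chromen-3-yl]-3,4-dimethoxy-2-(3-methylbut-2-en-1-yl)phenyl acetate | COc1cc(-c2coc3cc(OCc4ccccc4)cc(OCc4ccccc4)c3c2=O)c(OC(C)=O)c(CC=C(C)C)c1OC
F9 | step 8 | 6-(5,7-dihydroxy-4-oxo-4H-chromen-3-yl)-3,4-dimethoxy-2-(3-methylbut-2-en-1-yl)phenyl acetate | COc1cc(-c2coc3cc(O)cc(O)c3c2=O)c(OC(C)=O)c(CC=C(C)C)c1OC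
A1 | alternative 1 | 3-[4,5-dimethoxy-2-(methoxymethoxy)-3-(3-methylbut-2-en-1-yl)phenyl]-5,7-bis(methoxymethoxy)-2-(trimethylsilyl)-4H-chromen-4-one | COCOc1c(-c2c([Si](C)(C)C)oc3cc(OCOC)cc(OCOC)c3c2=O)cc(OC)c(OC)c1CC=C(C)C
A2 | alternative 1 | 2-hydroxy-4,6-bis(methoxymethoxy)benzaldehyde | COCOc1cc(O)c(C=O)c(OCOC)c1
A3 | alternative 1 | {[4,5-dimethoxy-2-(methoxymethoxy)-3-(3-methylbut-2-en-1-yl)phenyl]ethynyl}trimethylsilane | COCOc1c(C#C[Si](C)(C)C)cc(OC)c(OC)c1CC=C(C)C
A4 | alternative 2 | 3-[2-hydroxy-4,5-dimethoxy-3-(3-methylbut-2-en-1-yl)phenyl]-5,7-bis(methoxymethoxy)-4H-chromen-4-one | COc1cc(-c2coc3cc(OCOC)cc(OCOC)c3c2=O)c(O)c(CC=C(C)C)c1OC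
A5 | alternative 2 | 3-ethynyl-5,7-bis(methoxymethoxy)-4H-chromen-4-one | C#Cc1coc2cc(OCOC)cc(OCOC)c2c1=O
A6 | alternative 2 | pentacarbonyl(1,2-dimethoxy-6-methylhepta-2,5-dien-1-ylidene)chromium (alkene geometry not defined) | COC(C(OC)=CCC=C(C)C)=[Cr](=C=O)(=C=O)(=C=O)(=C=O)=C=O
A7 | alternative 3 | 5,7-dihydroxy-3-[4,5-dimethoxy-2-(methoxymethoxy)-3-(3-methylbut-2-en-1-yl)phenyl]-4H-chromen-4-one | COCOc1c(-c2coc3cc(O)cc(O)c3c2=O)cc(OC)c(OC)c1CC=C(C)C
A8 | alternative 3 | 1-methoxy-1,3-bis(trimethylsilyloxy)buta-1,3-diene (C1=C2 geometry not defined) | COC(O[Si](C)(C)C)=CC(=C)O[Si](C)(C)C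
A9 | alternative 3 | 3-bromo-5-[4,5-dimethoxy-2-(methoxymethoxy)-3-(3-methylbut-2-en-1-yl)phenyl]-4H-pyran-4-one | COCOc1c(-c2cocc(Br)c2=O)cc(OC)c(OC)c1CC=C(C)C
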